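The readings are simulated with constants of no real substance; the scatter is artificial.

The sum of target and starting material stays near the charge (104% at the end of Saturday's run, with an error of 1.5 percentage points on each reading), so we count starting material lost as target gained.

| setting | Saturday's | Thursday's | Monday's | Sunday's | north-west | south | south-east | east |
|---|---|---|---|---|---|---|---|---|
| starting material | 0.050 M | 0.025 M | 0.038 M | 0.050 M | 0.050 M | 0.050 M | 0.050 M | 0.050 M (fed, over 24.0 min) |
| reagent | 0.10 M | 0.10 M | 0.10 M | 0.20 M | 0.100 M | 0.100 M (fed, over 24.0 min) | 0.100 M | 0.100 M |
| remark | run made earlier | run made earlier | run made earlier | run made earlier | a single well-mixed tank run continuously and read at steady state, 30 min in it on average | a stirred flask in which reagent is dosed at a steady rate over 24.0 min without added volume, worked up at 30 min | everything together in a closed stirred flask, run for 30 min | a stirred flask in which starting material is dosed at a steady rate over 24.0 min without added volume, worked up at 30 min |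
| time |  |  |  |  |  | 30 min | 30 min | 30 min |

- Saturday's (time / min: target / %, starting material / %): 2.50: 3, 99; 8.00: 3, 95; 15.0: 11, 88; 20.0: 15, 81; 30.0: 33, 71
- Thursday's (time / min: target / %, starting material / %): 1.50: 1, 99; 5.00: 3, 95; 8.00: 4, 95; 12.0: 6, 92; 20.0: 14, 88
- Monday's (time / min: target / %, starting material / %): 4.00: 3, 99; 8.00: 4, 96; 10.0: 5, 93; 15.0: 10, 91; 20.0: 14, 88
- Sunday's (time / min: target / %, starting material / %): 1.50: 3, 98; 5.00: 7, 94; 8.00: 14, 86; 12.0: 21, 74; 20.0: 51, 52

(readings scatter by 1.5 percentage points)

- the set-up with the highest amount of target at the outlet or at the end, in percent of the starting material put in ("none" if the first two lie within 2 percentage points) (north-west / south / south-east / east / none)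
- amount of target at the outlet or at the end, in percent of the starting material put in, north-west
- amount of target at the outlet or at the end, in percent of the starting material put in, south
- amount of target at the outlet or at the end, in percent of the starting material put in, south-east
- amount of target at the outlet or at the end, in percent of the starting material put in, east

- the stated concentrations are those of everything mixed, before any reaction; amounts are the same in each set-up
- the feed brings no volume worth counting
- the earlier runs were made in a closed, stirred flask

Two of us argued at the board over the tank, north-west, against the closed flask, south-east. Saturday's run has the south-east recipe, and it kept 71% of its starting material at 30.0 min. That gives 0.0114 /min as the mean fractional rate: the logarithm of charged over left, divided by the time, which is the curve replaced by its mean.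

I held the pseudo-first-order picture, in which that rate stays constant. The closed flask then converts 29.0%. In the tank, converted over unconverted equals rate times mean time, which gives 25.5%, so on my view the tank loses.

My colleague objected that the curve is not flat. In Saturday's run the rate reads 0.00852 /min up to 15.0 min and 0.0143 /min after it, later faster than earlier. Thursday's run, with half the starting material, reads 0.00639 /min up to 20.0 min, lower than Saturday's 0.0105 /min over the same time. So these readings fit a rate that rises with the target made.

A tank has no curve, since its contents stay at outlet composition. To reach 40% it must hold 0.0222 /min, twice the mean. The forecast, hers, says “the mixture sits at high product level”. It gives north-west 40%, south 15%, south-east 30% and east 15%, with north-west best.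

The best set-up is north-west: the tank gives 45.6%, the highest, against south-east's 31.1%, south's 14.5% and east's 14.4%.

    target → over-reaction product (k = 7.60 × 10⁻⁷ /s)
    starting material + reagent → target + released group (k = 8.00 × 10⁻⁴ /M/s)
    starting material + reagent + released group → target + 2 released group (k = 0.230 /M²/s)

The tank's outlet held 54.3% of the starting material, so its fractional rate, lost over left per mean time, was 0.0280 /min, more than the forecast needed. My constant picture keeps the stretch of low target. The east flask ended with 85.6% of its whole charge unconverted, and reckoned on that charge its mean fractional rate is 0.00519 /min, below Saturday's mean and beside Thursday's 0.00639 /min.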